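## Retrosynthetic overview

- The strategy rests on the tetrahydropyran ring O1–C2(aryl)–C3–C4(OH)–C5–C6(arylethyl). Its C4 oxygen lies between the cis stereocentres C2 and C6, which is the pattern left by a hetero-Diels–Alder reaction of an aldehyde with a 2-silyloxydiene.
- Endgame: the two phenols are released last from benzyl ethers. The axial C4–OH comes from the C4 ketone by equatorial hydride delivery, and the ketone from the C3=C4 silyl enol ether.
- Key disconnection: O1–C2 and C5–C6. The only ring is closed in one enantioselective [4+2] step from diene 4 and aldehyde 8 under a chiral chromium Schiff-base catalyst.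
- Diene 4 comes from dehydrozingerone in two steps; aldehyde 8 comes from dihydroferulic acid in three steps.

Key step: step 6

Assumption: the catalyst made from (1R,2S)-1-aminoindan-2-ol is taken to direct the diene to the Re face of the aldehyde, as it does with simpler dienes; if the opposite sense is found, the mirror-image catalyst from (1S,2R)-1-aminoindan-2-ol is used instead.

## Route

Step 1
Reactants: 1 dehydrozingerone, (E)-4-(4-hydroxy-3-methoxyphenyl)but-3-en-2-one; 2 benzyl bromide
Product: 3 (E)-4-(4-benzyloxy-3-methoxyphenyl)but-3-en-2-one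
Conditions: BnBr (1.1 equiv), K2CO3, DMF, rt
Reagents that add atoms: benzyl bromide, BrCc1ccccc1
Why: Williamson ether synthesis; the phenoxide formed with K2CO3 is alkylated by benzyl bromide in an SN2 reaction, and the enone is inert to carbonate.

Step 2
Reactants: 3 (E)-4-(4-benzyloxy-3-methoxyphenyl)but-3-en-2-one
Product: 4 (E)-1-(4-benzyloxy-3-methoxyphenyl)-3-(triethylsilyloxy)buta-1,3-diene
Conditions: Et3SiOTf (1.2 equiv), Et3N (2 equiv), CH2Cl2, 0 °C; filtration through Et3N-deactivated alumina, used promptly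
Reagents that add atoms: triethylsilyl trifluoromethanesulfonate, CC[Si](CC)(CC)OS(=O)(=O)C(F)(F)F
Why: Silyl enol ether formation by soft enolisation; the methyl group is the only enolisable position, so the 2-silyloxydiene should form as a single regioisomer with the E-styryl geometry unchanged.

Step 3
Reactants: 5 dihydroferulic acid, 3-(4-hydroxy-3-methoxyphenyl)propanoic acid; 2 benzyl bromide
Product: 6 benzyl 3-(4-benzyloxy-3-methoxyphenyl)propanoate
Conditions: BnBr (2.3 equiv), K2CO3, DMF, 60 °C
Reagents that add atoms: benzyl bromide (two equivalents), BrCc1ccccc1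
Why: Williamson O-alkylation of the phenoxide together with carboxylate alkylation to the benzyl ester, both simple SN2 reactions under the same conditions.

Step 4
Reactants: 6 benzyl 3-(4-benzyloxy-3-methoxyphenyl)propanoate
Product: 7 3-(4-benzyloxy-3-methoxyphenyl)propan-1-ol
Conditions: LiAlH4, THF, 0 °C to rt; then Na2SO4·10H2O
Reagents that add atoms: none
Why: Ester reduction with LiAlH4 to the primary alcohol; the benzyl aryl ether is inert to hydride.

Step 5
Reactants: 7 3-(4-benzyloxy-3-methoxyphenyl)propan-1-ol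
Product: 8 3-(4-benzyloxy-3-methoxyphenyl)propanal
Conditions: Dess–Martin periodinane, CH2Cl2, rt; used freshly prepared
Reagents that add atoms: none
Why: Dess–Martin oxidation stops cleanly at the aldehyde under neutral, water-free conditions, avoiding over-oxidation and aldol self-condensation.

Step 6
Reactants: 4 (E)-1-(4-benzyloxy-3-methoxyphenyl)-3-(triethylsilyloxy)buta-1,3-diene; 8 3-(4-benzyloxy-3-methoxyphenyl)propanal
Product: 9 (2S,6S)-2-(4-benzyloxy-3-methoxyphenyl)-6-[2-(4-benzyloxy-3-methoxyphenyl)ethyl]-4-(triethylsilyloxy)-5,6-dihydro-2H-pyran (ring numbered as in the overview; C3=C4 silyl enol ether, C2 and C6 substituents cis)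
Conditions: 4 (1.3 equiv), 8 (1.0 equiv), CrCl(C27H29NO2) (5–10 mol%; chloride complex of trivalent chromium with the dianion of the Schiff base of (1R,2S)-1-aminoindan-2-ol and 3-(1-adamantyl)-2-hydroxy-5-methylbenzaldehyde), powdered 4 Å MS, minimal acetone, rt; filtration through Et3N-deactivated silica
Reagents that add atoms: none
Why: The aldehyde oxygen of 8 binds to the Lewis-acidic trivalent chromium centre and the diene adds in a concerted but asynchronous [4+2] cycloaddition, in which the nucleophilic CH2 terminus of the silyl enol ether bonds to the carbonyl carbon (C5–C6) ahead of O1–C2; in the stepwise limit this is a Mukaiyama aldol followed by 6-endo-trig closure of the alkoxide onto the silyloxy-stabilised cation, which gives the same ring. The closest known reaction type is the hetero-Diels–Alder reaction of unbranched aliphatic aldehydes with 1-substituted 2-silyloxybutadienes under tridentate Schiff-base chromium chloride catalysts, and the electron-rich aryl group should raise the diene HOMO enough to offset its conjugation. The pyran ring is closed by this intermolecular cycloaddition, which forms both ring bonds in one step. C6 is set by the catalyst, which shields one face of the bound aldehyde so that the diene attacks the Re face (6S); C2 is set relative to C6 by the endo orientation of the aldehyde side chain towards the E-configured diene, which places aryl and arylethyl cis (2S). The step needs regio-, endo- and enantioselectivity: the regiochemistry is fixed by the polarisation of the 2-silyloxydiene, the endo preference by the E-styryl geometry with no Z substituent to hinder the s-cis conformer, and the facial selectivity by the aminoindanol-derived ligand.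

Step 7
Reactants: 9 (2S,6S)-2-(4-benzyloxy-3-methoxyphenyl)-6-[2-(4-benzyloxy-3-methoxyphenyl)ethyl]-4-(triethylsilyloxy)-5,6-dihydro-2H-pyran
Product: 10 (2S,6S)-2-(4-benzyloxy-3-methoxyphenyl)-6-[2-(4-benzyloxy-3-methoxyphenyl)ethyl]tetrahydro-4H-pyran-4-one
Conditions: Bu4NF, AcOH (1:1), THF, 0 °C
Reagents that add atoms: none
Why: Fluoride-mediated desilylation of the silyl enol ether with in-situ protonation by AcOH should give the ketone without strong acid (which would ionise the electron-rich benzylic C2–O1 bond) or free enolate (which would open the ring by retro-oxa-Michael reaction), so C2 and C6 are untouched.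

Step 8
Reactants: 10 (2S,6S)-2-(4-benzyloxy-3-methoxyphenyl)-6-[2-(4-benzyloxy-3-methoxyphenyl)ethyl]tetrahydro-4H-pyran-4-one
Product: 11 (2S,4S,6S)-2-(4-benzyloxy-3-methoxyphenyl)-6-[2-(4-benzyloxy-3-methoxyphenyl)ethyl]tetrahydro-2H-pyran-4-ol (4-OH axial, trans to both ring substituents)
Conditions: LiBH(s-Bu)3 (L-selectride, 1.3 equiv), THF, −78 °C; then H2O
Reagents that add atoms: none
Why: Diastereoselective ketone reduction; in the chair with both C2 and C6 substituents equatorial, the bulky tri-sec-butylborohydride should attack from the equatorial direction and give the axial 4S alcohol.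

Step 9
Reactants: 11 (2S,4S,6S)-2-(4-benzyloxy-3-methoxyphenyl)-6-[2-(4-benzyloxy-3-methoxyphenyl)ethyl]tetrahydro-2H-pyran-4-ol
Product: 12 (2S,4S,6S)-2-(4-hydroxy-3-methoxyphenyl)-6-[2-(4-hydroxy-3-methoxyphenyl)ethyl]tetrahydro-2H-pyran-4-ol (target)
Conditions: H2 (1 atm), 10% Pd/C, EtOAc, rt; stopped once 11 and the mono-benzyl ether are consumed
Reagents that add atoms: none
Why: Catalytic hydrogenolysis of the two benzyl aryl ethers; ArO–CH2Ph bonds should cleave much faster than the dialkyl-type benzylic C2–O1 bond in neutral EtOAc, and no stereocentre is touched.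

## Compound list

1 | dehydrozingerone, (E)-4-(4-hydroxy-3-methoxyphenyl)but-3-en-2-one | COc1cc(/C=C/C(C)=O)ccc1O | starting material
2 | benzyl bromide | BrCc1ccccc1 | starting material
3 | (E)-4-(4-benzyloxy-3-methoxyphenyl)but-3-en-2-one | COc1cc(/C=C/C(C)=O)ccc1OCc1ccccc1 | intermediate
4 | (E)-1-(4-benzyloxy-3-methoxyphenyl)-3-(triethylsilyloxy)buta-1,3-diene | C=C(O[Si](CC)(CC)CC)/C=C/c1ccc(OCc2ccccc2)c(OC)c1 | intermediate
5 | dihydroferulic acid, 3-(4-hydroxy-3-methoxyphenyl)propanoic acid | COc1cc(CCC(=O)O)ccc1O | starting material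
6 | benzyl 3-(4-benzyloxy-3-methoxyphenyl)propanoate | COc1cc(CCC(=O)OCc2ccccc2)ccc1OCc1ccccc1 | intermediate
7 | 3-(4-benzyloxy-3-methoxyphenyl)propan-1-ol | COc1cc(CCCO)ccc1OCc1ccccc1 | intermediate
8 | 3-(4-benzyloxy-3-methoxyphenyl)propanal | COc1cc(CCC=O)ccc1OCc1ccccc1 | intermediate
9 | (2S,6S)-2-(4-benzyloxy-3-methoxyphenyl)-6-[2-(4-benzyloxy-3-methoxyphenyl)ethyl]-4-(triethylsilyloxy)-5,6-dihydro-2H-pyran | COc1cc(CC[C@H]2CC(O[Si](CC)(CC)CC)=C[C@@H](c3ccc(OCc4ccccc4)c(OC)c3)O2)ccc1OCc1ccccc1 | intermediate
10 | (2S,6S)-2-(4-benzyloxy-3-methoxyphenyl)-6-[2-(4-benzyloxy-3-methoxyphenyl)ethyl]tetrahydro-4H-pyran-4-one | COc1cc(CC[C@H]2CC(=O)C[C@@H](c3ccc(OCc4ccccc4)c(OC)c3)O2)ccc1OCc1ccccc1 | intermediate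
11 | (2S,4S,6S)-2-(4-benzyloxy-3-methoxyphenyl)-6-[2-(4-benzyloxy-3-methoxyphenyl)ethyl]tetrahydro-2H-pyran-4-ol | COc1cc(CC[C@H]2C[C@H](O)C[C@@H](c3ccc(OCc4ccccc4)c(OC)c3)O2)ccc1OCc1ccccc1 | intermediate
12 | (2S,4S,6S)-2-(4-hydroxy-3-methoxyphenyl)-6-[2-(4-hydroxy-3-methoxyphenyl)ethyl]tetrahydro-2H-pyran-4-ol | COc1cc(CC[C@H]2C[C@H](O)C[C@@H](c3ccc(O)c(OC)c3)O2)ccc1O | target

## Step count and risks

Total step count: 9. Longest linear sequence: 7 steps (5 → 6 → 7 → 8 → 9 → 10 → 11 → 12).

Steps most likely to fail: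

1. Step 6. The styrene-conjugated diene may add slowly, which leaves time for its hydrolysis or oligomerisation, or the reaction may drift into an open-chain Mukaiyama aldol pathway with loss of endo and facial selectivity. The fallback sets out from 3 and 8 and returns at 10. The methyl ketone 3 is converted with chlorodiisopinocampheylborane and Et3N in Et2O at 0 °C into its enol borinate, which is added to aldehyde 8 at −78 °C and worked up with H2O2 in pH 7 buffer. The enantiomer of the boron reagent is chosen for Re-face attack, and this aldol should give (S,E)-1,7-bis(4-benzyloxy-3-methoxyphenyl)-5-hydroxyhept-1-en-3-one F1. Acid-promoted 6-endo-trig oxa-Michael cyclisation of the hydroxy enone (Amberlyst-15, CH2Cl2, rt) under thermodynamic control should then give the 2,6-cis ketone 10.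

2. Step 9. Over-reduction may occur: once the phenols are free, the catalyst may also cleave the benzylic C2–O1 bond and open the pyran. The fallback sets out from 1 and 5 and returns at 12, carrying the phenols as allyl ethers so that no hydrogenolysis is needed.
   - Diene branch: allyl bromide and K2CO3 in DMF convert 1 into (E)-4-(4-allyloxy-3-methoxyphenyl)but-3-en-2-one F4, and Et3SiOTf/Et3N gives (E)-1-(4-allyloxy-3-methoxyphenyl)-3-(triethylsilyloxy)buta-1,3-diene F5.
   - Aldehyde branch: acid 5 is bis-allylated to allyl 3-(4-allyloxy-3-methoxyphenyl)propanoate F6, reduced with LiAlH4 to 3-(4-allyloxy-3-methoxyphenyl)propan-1-ol F7 and oxidised with Dess–Martin periodinane to 3-(4-allyloxy-3-methoxyphenyl)propanal F8.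
   - Ring and endgame: the same chromium-catalysed cycloaddition should give the bis-allyl silyl enol ether F9, buffered Bu4NF the bis-allyl ketone F10, and LiBH(s-Bu)3 the bis-allyl axial alcohol F11. The allyl ethers are then removed with Pd(PPh3)4 and morpholine in THF at rt to give 12.

3. Step 8. Equatorial attack may not be selective enough, or the basic hydride reagent may open the β-alkoxy ketone by retro-oxa-Michael reaction. The fallback sets out from 10 and returns at 11. Reduction with NaBH4 in MeOH at 0 °C should give mainly the equatorial alcohol, (2S,4R,6S)-2-(4-benzyloxy-3-methoxyphenyl)-6-[2-(4-benzyloxy-3-methoxyphenyl)ethyl]tetrahydro-2H-pyran-4-ol F2. Mitsunobu inversion with 4-nitrobenzoic acid, PPh3 and diisopropyl azodicarboxylate in THF gives the axial ester, (2S,4S,6S)-2-(4-benzyloxy-3-methoxyphenyl)-6-[2-(4-benzyloxy-3-methoxyphenyl)ethyl]tetrahydro-2H-pyran-4-yl 4-nitrobenzoate F3. Methanolysis with K2CO3 in MeOH then gives 11.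

## Further compounds

F1 | step 6 | (S,E)-1,7-bis(4-benzyloxy-3-methoxyphenyl)-5-hydroxyhept-1-en-3-one | COc1cc(CC[C@H](O)CC(=O)/C=C/c2ccc(OCc3ccccc3)c(OC)c2)ccc1OCc1ccccc1
F2 | step 8 | (2S,4R,6S)-2-(4-benzyloxy-3-methoxyphenyl)-6-[2-(4-benzyloxy-3-methoxyphenyl)ethyl]tetrahydro-2H-pyran-4-ol | COc1cc(CC[C@H]2C[C@@H](O)C[C@@H](c3ccc(OCc4ccccc4)c(OC)c3)O2)ccc1OCc1ccccc1
F3 | step 8 | (2S,4S,6S)-2-(4-benzyloxy-3-methoxyphenyl)-6-[2-(4-benzyloxy-3-methoxyphenyl)ethyl]tetrahydro-2H-pyran-4-yl 4-nitrobenzoate | COc1cc(CC[C@H]2C[C@H](OC(=O)c3ccc([N+](=O)[O-])cc3)C[C@@H](c3ccc(OCc4ccccc4)c(OC)c3)O2)ccc1OCc1ccccc1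
F4 | step 9 | (E)-4-(4-allyloxy-3-methoxyphenyl)but-3-en-2-one | COc1cc(/C=C/C(C)=O)ccc1OCC=C
F5 | step 9 | (E)-1-(4-allyloxy-3-methoxyphenyl)-3-(triethylsilyloxy)buta-1,3-diene | C=C(O[Si](CC)(CC)CC)/C=C/c1ccc(OCC=C)c(OC)c1
F6 | step 9 | allyl 3-(4-allyloxy-3-methoxyphenyl)propanoate | COc1cc(CCC(=O)OCC=C)ccc1OCC=C
F7 | step 9 | 3-(4-allyloxy-3-methoxyphenyl)propan-1-ol | COc1cc(CCCO)ccc1OCC=C
F8 | step 9 | 3-(4-allyloxy-3-methoxyphenyl)propanal | COc1cc(CCC=O)ccc1OCC=C
F9 | step 9 | (2S,6S)-2-(4-allyloxy-3-methoxyphenyl)-6-[2-(4-allyloxy-3-methoxyphenyl)ethyl]-4-(triethylsilyloxy)-5,6-dihydro-2H-pyran | COc1cc(CC[C@H]2CC(O[Si](CC)(CC)CC)=C[C@@H](c3ccc(OCC=C)c(OC)c3)O2)ccc1OCC=C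
F10 | step 9 | (2S,6S)-2-(4-allyloxy-3-methoxyphenyl)-6-[2-(4-allyloxy-3-methoxyphenyl)ethyl]tetrahydro-4H-pyran-4-one | COc1cc(CC[C@H]2CC(=O)C[C@@H](c3ccc(OCC=C)c(OC)c3)O2)ccc1OCC=C
F11 | step 9 | (2S,4S,6S)-2-(4-allyloxy-3-methoxyphenyl)-6-[2-(4-allyloxy-3-methoxyphenyl)ethyl]tetrahydro-2H-pyran-4-ol | COc1cc(CC[C@H]2C[C@H](O)C[C@@H](c3ccc(OCC=C)c(OC)c3)O2)ccc1OCC=C
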